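**Strategy**

Cuts: (a) the C10′ and C13′ carbonyls of the side chain are folded back, with loss of one water, into a 2-alkyl-5-methylfuran. (b) The lactone O2–C1 bond and the C3–H bond are cut together, giving an achiral 2-acyl-4,6-dimethoxybenzaldehyde. (c) The C3–C1′ bond is cut to 4,6-dimethoxyphthalide and a C9 organolithium. (d) The C9′–C10′ bond (CH2 to furan C2) is cut to 2-methylfuran and 1,9-dibromononane.
Enabling feature: C1 and C3 of the five-membered lactone ring sit on the adjacent benzene carbons C7a and C3a. Together they have the oxidation level of ArCHO plus ArC(=O)R, so adding the formyl C–H across the ortho C=O builds the whole ring as an isomerisation. The 1,4-spacing of C10′ and C13′ is what allows the furan mask.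
Forward order: the C9 chain goes onto the furan, then onto the arene by opening the lactone of the regioisomeric phthalide at its carbonyl. The freed CH2OH is oxidised, the lactone ring is closed in the reverse orientation, and the furan ring is opened last.
Stereochemistry: C3 (S) is the only stereocentre. The chiral bisphosphine on rhodium creates it from the achiral keto aldehyde (hydride to the Re face of the ketone), and no later step touches it.

Key step: step 7

Locants: phthalide numbering (C1 lactone carbonyl, O2, C3 carbinol); the side chain is C1′–C14′ counted from C3.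
Assumption: (S,S,R,R)-DuanPhos is taken as the ligand antipode that leads to (S)-3-n-alkylphthalides. If the sense is the opposite, the equally available (R,R,S,S) antipode is used and nothing else changes.

Step 1
Reactants: 1 2-methylfuran; 2 1,9-dibromononane
Product: 4 2-(9-bromononyl)-5-methylfuran, via 5-methyl-2-furyllithium 3 (not isolated)
Conditions: n-BuLi (1.0 equiv), THF, −78 → 0 °C; then cannulated into 2 (3 equiv), THF, −78 °C → rt
Reagents that add atoms: none
Why: α-Lithiation of the furan at its only free α-position followed by SN2 alkylation with a primary bromide is standard, and inverse addition to a threefold excess of the symmetrical dibromide should keep double alkylation low, with surplus 2 recovered by distillation.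

Step 2
Reactants: 4 2-(9-bromononyl)-5-methylfuran
Product: 5 2-(9-iodononyl)-5-methylfuran
Conditions: NaI (3 equiv), acetone, reflux, dark
Reagents that add atoms: sodium iodide, [Na+].[I-]
Why: Finkelstein exchange, driven by precipitation of sodium bromide, supplies the primary iodide needed for a fast and clean lithium–halogen exchange, and the neutral medium leaves the furan alone.

Step 3
Reactants: 6 methyl 3,5-dimethoxybenzoate
Product: 8 methyl 2-formyl-3,5-dimethoxybenzoate, via aryl iminium chloride 7 (not isolated)
Conditions: POCl3 (1.5 equiv), DMF, 0 → 90 °C; then ice–water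
Reagents that add atoms: N,N-dimethylformamide, CN(C)C=O; water, O
Why: In this Vilsmeier–Haack formylation the chloroiminium ion should attack C2 (ortho to one methoxy group, para to the other) rather than the crowded C4 between the two methoxy groups, and hydrolysis of 7 releases the aldehyde with the ester intact.

Step 4
Reactants: 8 methyl 2-formyl-3,5-dimethoxybenzoate
Product: 10 4,6-dimethoxyphthalide, via hydroxy ester 9 (not isolated)
Conditions: NaBH4, MeOH, 0 °C → rt; then 1 M HCl
Reagents that add atoms: none
Why: Chemoselective borohydride reduction of the aldehyde beside the ester gives benzylic alcohol 9, which lies ortho to the ester and should close by intramolecular transesterification (5-exo-trig lactonisation), completed by the acidic work-up.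

Step 5
Reactants: 5 2-(9-iodononyl)-5-methylfuran; 10 4,6-dimethoxyphthalide
Product: 14 1-[2-(hydroxymethyl)-3,5-dimethoxyphenyl]-10-(5-methylfuran-2-yl)decan-1-one, via alkyllithium 11 (not isolated), via lithium lactolate 12 (not isolated), via lactol 13 (not isolated)
Conditions: 5, t-BuLi (2.0 equiv), Et2O–pentane, −78 °C; then cannulated into 10 (1.1 equiv), THF, −78 °C; sat. aq NH4Cl at −78 °C
Reagents that add atoms: none
Why: Lithium–iodine exchange (the second equivalent of t-BuLi destroys the tert-butyl iodide) gives 11, and its 1,2-addition to the lactone carbonyl, which is meta to both methoxy groups and so not deactivated, should stop at the cyclic tetrahedral alkoxide 12 at −78 °C as in the familiar lactone-to-lactol mono-addition of organolithiums, so the ketone appears only after the cold quench through ring–chain tautomerism of 13.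

Step 6
Reactants: 14 1-[2-(hydroxymethyl)-3,5-dimethoxyphenyl]-10-(5-methylfuran-2-yl)decan-1-one
Product: 15 2,4-dimethoxy-6-[10-(5-methylfuran-2-yl)decanoyl]benzaldehyde
Conditions: activated MnO2 (15 equiv), CH2Cl2, rt
Reagents that add atoms: none
Why: In this MnO2 oxidation of an electron-rich benzylic primary alcohol only the open tautomer 14 can react (hemiketal 13 is tertiary) and it is replenished by equilibration, while the neutral heterogeneous medium avoids dehydration of the hemiketal, intramolecular aldol closure of the product and attack on the furan.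

Step 7
Reactants: 15 2,4-dimethoxy-6-[10-(5-methylfuran-2-yl)decanoyl]benzaldehyde
Product: 16 (S)-5,7-dimethoxy-3-[9-(5-methylfuran-2-yl)nonyl]phthalide
Conditions: [Rh(cod)Cl]2 (5 mol %), (S,S,R,R)-DuanPhos (10 mol %), AgNO3 (10 mol %), PhMe, 100 °C, Ar
Reagents that add atoms: none
Why: The Rh(I)–DuanPhos cation freed by AgNO3 (the weakly bound nitrate tempers decarbonylation) adds oxidatively into the formyl C–H bond while the neighbouring ketone oxygen binds rhodium, giving a six-membered chelated acyl rhodium(III) hydride. Insertion of the ketone C=O into Rh–H makes the C3–H bond and a six-membered acyl(alkoxo)rhodacycle (Rh, C1, C7a, C3a, C3, O2), and C–O reductive elimination then forms O2–C1 and returns Rh(I). The reaction type is the known Rh(I)/chiral bisphosphine intramolecular ketone hydroacylation of 2-acylbenzaldehydes, established for aryl n-alkyl ketones that give 3-alkylphthalides. The single ring closed is the five-membered lactone, made by ring-contracting reductive elimination, formally a 5-exo-trig attack of the C3 alkoxide on the acyl carbon. C3 is set by catalyst control: in the rigid chelate the ligand quadrants distinguish the flat aryl tether from the linear alkyl chain, so hydride should reach the Re face of the ketone and give the S configuration. The step needs enantioface selectivity and preference for hydroacylation over decarbonylation, both secured by the fixed ortho arrangement of the two carbonyl groups that keeps rhodium chelated, and the remote, fully α-substituted furan offers no competing carbonyl or reactive C–H site.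

Step 8
Reactants: 16 (S)-5,7-dimethoxy-3-[9-(5-methylfuran-2-yl)nonyl]phthalide
Product: 17 CJ-13,015, (S)-3-(10,13-dioxotetradecyl)-5,7-dimethoxyphthalide
Conditions: AcOH–H2O (3:1), cat. H2SO4, 100 °C
Reagents that add atoms: water, O
Why: In this acid-catalysed hydrolysis of a 2,5-dialkylfuran (reverse Paal–Knorr reaction) α-protonation, addition of water and ring opening give the 1,4-diketone, while the aryl methyl ethers are inert, a transiently opened lactone recloses in acid, and C3 should keep its configuration because a cation there would get no help from the two meta methoxy groups and would be destabilised by the adjacent acyl-bearing carbon.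

**Compound list**

1 | 2-methylfuran | Cc1ccco1 | starting material
2 | 1,9-dibromononane | BrCCCCCCCCCBr | starting material
3 | 5-methyl-2-furyllithium | Cc1ccc([Li])o1 | intermediate
4 | 2-(9-bromononyl)-5-methylfuran | Cc1ccc(CCCCCCCCCBr)o1 | intermediate
5 | 2-(9-iodononyl)-5-methylfuran | Cc1ccc(CCCCCCCCCI)o1 | intermediate
6 | methyl 3,5-dimethoxybenzoate | COC(=O)c1cc(OC)cc(OC)c1 | starting material
7 | [2,4-dimethoxy-6-(methoxycarbonyl)benzylidene]dimethyliminium chloride | COC(=O)c1cc(OC)cc(OC)c1C=[N+](C)C.[Cl-] | intermediate
8 | methyl 2-formyl-3,5-dimethoxybenzoate | COC(=O)c1cc(OC)cc(OC)c1C=O | intermediate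
9 | methyl 2-(hydroxymethyl)-3,5-dimethoxybenzoate | COC(=O)c1cc(OC)cc(OC)c1CO | intermediate
10 | 4,6-dimethoxyphthalide (4,6-dimethoxyisobenzofuran-1(3H)-one) | COc1cc(OC)c2c(c1)C(=O)OC2 | intermediate
11 | 9-(5-methylfuran-2-yl)nonyllithium | Cc1ccc(CCCCCCCCC[Li])o1 | intermediate
12 | lithium 4,6-dimethoxy-1-[9-(5-methylfuran-2-yl)nonyl]-1,3-dihydroisobenzofuran-1-olate (racemic) | [Li+].[O-]C1(CCCCCCCCCc2ccc(C)o2)OCc2c(OC)cc(OC)cc21 | intermediate
13 | 4,6-dimethoxy-1-[9-(5-methylfuran-2-yl)nonyl]-1,3-dihydroisobenzofuran-1-ol (racemic ring tautomer of 14) | OC1(CCCCCCCCCc2ccc(C)o2)OCc2c(OC)cc(OC)cc21 | intermediate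
14 | 1-[2-(hydroxymethyl)-3,5-dimethoxyphenyl]-10-(5-methylfuran-2-yl)decan-1-one | COc1cc(OC)c(CO)c(c1)C(=O)CCCCCCCCCc1ccc(C)o1 | intermediate
15 | 2,4-dimethoxy-6-[10-(5-methylfuran-2-yl)decanoyl]benzaldehyde | COc1cc(OC)c(C=O)c(c1)C(=O)CCCCCCCCCc1ccc(C)o1 | intermediate
16 | (S)-5,7-dimethoxy-3-[9-(5-methylfuran-2-yl)nonyl]phthalide | COc1cc(OC)c2c(c1)[C@H](CCCCCCCCCc1ccc(C)o1)OC2=O | intermediate
17 | CJ-13,015, (S)-3-(10,13-dioxotetradecyl)-5,7-dimethoxyphthalide | COc1cc(OC)c2c(c1)[C@H](CCCCCCCCCC(=O)CCC(C)=O)OC2=O | target

**Step count**

Total steps: 8. Longest linear sequence: 6 steps (1, 2, 5, 6, 7, 8 from 2-methylfuran, or equally 3, 4, 5, 6, 7, 8 from methyl 3,5-dimethoxybenzoate).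

**Steps most likely to fail**

Step 7. Oxidative addition into the formyl C–H bond may be slow, because the formyl group is flanked by a methoxy and an acyl group and sits on an electron-rich ring. Decarbonylation of the acyl rhodium species could then take over, or facial selectivity could erode at the temperature needed.

The fallback sets C3 with an external hydride. It sets out from 14. Noyori asymmetric transfer hydrogenation (RuCl[(S,S)-TsDPEN](p-cymene), HCO2Na, aqueous MeOH, 40 °C) should reduce the aryl alkyl ketone to (1S)-1-[2-(hydroxymethyl)-3,5-dimethoxyphenyl]-10-(5-methylfuran-2-yl)decan-1-ol F1. Oxidative lactonisation with catalytic TEMPO and PhI(OAc)2 in CH2Cl2 prefers the primary alcohol. It then passes through (3S)-5,7-dimethoxy-3-[9-(5-methylfuran-2-yl)nonyl]-1,3-dihydroisobenzofuran-1-ol F2 and comes back to the route at 16.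

Step 5. The tetrahedral adduct may collapse early and take up a second equivalent of organolithium, or the lactone CH2 may be deprotonated instead of the carbonyl being attacked.

The fallback adds the chain at the aldehyde oxidation level, where over-addition is impossible. It sets out from 10 and 4. DIBAL-H (CH2Cl2, −78 °C) reduces 10 to 4,6-dimethoxy-1,3-dihydroisobenzofuran-1-ol F3. Bromide 4 with Mg in THF gives [9-(5-methylfuran-2-yl)nonyl]magnesium bromide F4. Just over two equivalents of this reagent (the first is spent on the lactol OH) add to the open hydroxy aldehyde form. The product is racemic 1-[2-(hydroxymethyl)-3,5-dimethoxyphenyl]-10-(5-methylfuran-2-yl)decan-1-ol F5.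

A double Swern oxidation follows ((COCl)2, DMSO, i-Pr2NEt, CH2Cl2, −78 °C). Both hydroxyl groups are activated before base is added, which avoids the lactol-to-lactone shunt. The sequence comes back to the route at 15.

Step 8. Hydrolysis may stall. The protonated furan may oligomerise or be captured by the electron-rich benzene ring, and the liberated diketone may undergo aldol cyclisation in hot acid.

The fallback opens the furan by oxidation and reduction instead of hydrolysis. It sets out from 16. mCPBA (1.0 equiv, CH2Cl2, 0 °C) should open the 2,5-dialkylfuran to (S)-3-[(Z)-10,13-dioxotetradec-11-enyl]-5,7-dimethoxyphthalide F6. Zn dust in AcOH at rt then reduces the enedione C=C and comes back to the route at 17.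

**Further compounds**

F1 | step 7 | (1S)-1-[2-(hydroxymethyl)-3,5-dimethoxyphenyl]-10-(5-methylfuran-2-yl)decan-1-ol | COc1cc(OC)c(CO)c(c1)[C@H](CCCCCCCCCc1ccc(C)o1)O
F2 | step 7 | (3S)-5,7-dimethoxy-3-[9-(5-methylfuran-2-yl)nonyl]-1,3-dihydroisobenzofuran-1-ol (C1 epimers) | COc1cc(OC)c2c(c1)[C@H](CCCCCCCCCc1ccc(C)o1)OC2O
F3 | step 5 | 4,6-dimethoxy-1,3-dihydroisobenzofuran-1-ol | COc1cc(OC)c2c(c1)C(O)OC2
F4 | step 5 | [9-(5-methylfuran-2-yl)nonyl]magnesium bromide | Cc1ccc(CCCCCCCCC[Mg]Br)o1
F5 | step 5 | racemic 1-[2-(hydroxymethyl)-3,5-dimethoxyphenyl]-10-(5-methylfuran-2-yl)decan-1-ol | COc1cc(OC)c(CO)c(c1)C(O)CCCCCCCCCc1ccc(C)o1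
F6 | step 8 | (S)-3-[(Z)-10,13-dioxotetradec-11-enyl]-5,7-dimethoxyphthalide | COc1cc(OC)c2c(c1)[C@H](CCCCCCCCCC(=O)/C=C\C(C)=O)OC2=O
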